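**Plan**

Numbering follows spiro[5.5]undecane: ring A = C1–C6 (C1 CHMe, C4 CHBr, C5 CMe2, C6 spiro), ring B = C6–C11 (C9 CMeCl, C10 CHBr).
Retrosynthesis cuts, in order: C7–C8 of ring B; the C9–Cl/C10–Br pair (back to a Z-allylic alcohol); C1–H; C5–C6 with C4–Br of ring A (back to an acyclic triene); then C1–C2 and C6–C11 of a tetrasubstituted alkene (back to methyl acetoacetate).
Forward: acetoacetate alkylation, Z-enol triflate and iron-catalysed coupling give a geometrically defined tetrasubstituted alkene; a bromonium cyclisation closes ring A first; ring B is closed last by ring-closing metathesis at C7=C8, followed by diimide reduction.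
Stereochemistry: C4 from a chiral Lewis-base bromination catalyst; C6 from the alkene geometry through a chair transition state; C1 from hydrogenation directed by the C7 hydroxymethyl group; C9 and C10 from a ligand-controlled anti bromochlorination of the Z-alkene.
Enabling feature: C7 and C8 are the only adjacent ring-B atoms that are plain CH2 groups, and each hangs on a fully substituted carbon (C6, C9). Closing ring B there creates no stereocentre and lets the equatorial C9–Cl/C10–Br pair be set on the open chain; anti addition to the finished spirocycle would give the diaxial pair instead, because C5 (CMe2) cannot sit axial on ring B.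

Key step: step 13

Remark: the bromination catalyst (step 7) and the Schiff-base ligand (step 9) are each used as the enantiomer that delivers the configuration drawn; compounds 1, 3 and 7 are taken as commercial.

**Route**

Step 1
Reactants: 1 3-methylfuran-2(5H)-one
Product: 2 methyl (2Z)-4-bromo-2-methylbut-2-enoate
Conditions: HBr (g), MeOH, 0 °C to rt
Reagents that add atoms: hydrogen bromide, Br; methanol, CO
Why: Acid-mediated lactone opening, in which bromide cleaves the allylic C–O bond of the protonated butenolide (SN2) and the acid is esterified by the solvent; the ring has already fixed the Z geometry that later makes C8 and C11 cis.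

Step 2
Reactants: 3 methyl acetoacetate; 2 methyl (2Z)-4-bromo-2-methylbut-2-enoate
Product: 4 dimethyl (2Z)-5-acetyl-2-methylhex-2-enedioate (racemic at the acidic CH)
Conditions: K2CO3, acetone, 0 °C to rt
Reagents that add atoms: none
Why: Acetoacetic ester C-alkylation of a soft enolate with a primary allylic bromide (SN2), the α-methyl group making the enoate a poor Michael acceptor; the new CH centre is labile and is erased in step 3.

Step 3
Reactants: 4 dimethyl (2Z)-5-acetyl-2-methylhex-2-enedioate
Product: 6 dimethyl (2Z,5Z)-2-methyl-5-{1-[(trifluoromethanesulfonyl)oxy]ethylidene}hex-2-enedioate, via sodium Z-enolate 5 (not isolated)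
Conditions: NaH, THF, 0 °C; then Tf2O, −78 to 0 °C
Reagents that add atoms: trifluoromethanesulfonic anhydride, O=S(=O)(OS(=O)(=O)C(F)(F)F)C(F)(F)F
Why: O-sulfonylation of the chelated sodium enolate of the β-keto ester (stereoselective enol triflate formation) should place the triflate cis to the ester carbon C7, which fixes the geometry of the future tetrasubstituted alkene.

Step 4
Reactants: 6 dimethyl (2Z,5Z)-2-methyl-5-{1-[(trifluoromethanesulfonyl)oxy]ethylidene}hex-2-enedioate; 7 5-bromo-2-methylpent-2-ene
Product: 9 methyl (2Z,5Z)-5-(methoxycarbonyl)-2,6,10-trimethylundeca-2,5,9-trienoate, via homoprenylmagnesium bromide 8 (not isolated)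
Conditions: Mg, THF, rt; then 6, Fe(acac)3 (5 mol%), THF/NMP, −30 °C
Reagents that add atoms: none
Why: Iron-catalysed Kumada-type coupling of an alkyl Grignard reagent with an enol triflate is faster than addition to the esters and keeps the alkene geometry, so the homoprenyl chain should end cis to C7 and the methyl cis to C11.

Step 5
Reactants: 9 methyl (2Z,5Z)-5-(methoxycarbonyl)-2,6,10-trimethylundeca-2,5,9-trienoate
Product: 10 (2Z,5Z)-5-(hydroxymethyl)-2,6,10-trimethylundeca-2,5,9-trien-1-ol
Conditions: i-Bu2AlH, CH2Cl2, −78 to 0 °C; aqueous potassium sodium tartrate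
Reagents that add atoms: none
Why: 1,2-Reduction of both conjugated esters by the aluminium hydride should give the two allylic alcohols without touching the alkenes.

Step 6
Reactants: 10 (2Z,5Z)-5-(hydroxymethyl)-2,6,10-trimethylundeca-2,5,9-trien-1-ol
Product: 11 (2Z,5Z)-5-(acetoxymethyl)-2,6,10-trimethylundeca-2,5,9-trien-1-yl acetate
Conditions: Ac2O, pyridine, DMAP (cat.), CH2Cl2, 0 °C to rt
Reagents that add atoms: acetic anhydride, CC(=O)OC(C)=O
Why: DMAP-catalysed acylation of both primary alcohols; the acetates lower the nucleophilicity of the two internal alkenes and keep the oxygens from trapping cations in step 7.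

Step 7
Reactants: 11 (2Z,5Z)-5-(acetoxymethyl)-2,6,10-trimethylundeca-2,5,9-trien-1-yl acetate
Product: 12 (2Z)-4-[(1R,3R)-1-(acetoxymethyl)-3-bromo-2,2-dimethyl-6-methylidenecyclohexyl]-2-methylbut-2-en-1-yl acetate
Conditions: 1,3-dibromo-5,5-dimethylhydantoin (1.05 equiv), chiral BINOL-derived thiophosphoramide Lewis base (10 mol%), toluene/CH2Cl2, −78 °C
Reagents that add atoms: 1,3-dibromo-5,5-dimethylhydantoin, CC1(C)N(Br)C(=O)N(Br)C1=O
Why: Proposed new method: the chiral Lewis base should transfer Br+ enantioselectively to the terminal trisubstituted alkene (the least hindered, and the only one without an allylic acetoxy group), and the bromonium ion is then opened at C5 by C6 of the tetrasubstituted alkene through a chair transition state, so that C4 is set by the catalyst and C6 by the alkene geometry (the arm cis to the methyl becomes equatorial and cis to bromine), after which the C1 cation loses a methyl proton (any endocyclic C1=C2 isomer would converge in step 10); the closest known reactions are the catalytic enantioselective bromocyclisation of homogeranyl arenes and the bromonium-induced cyclisation of geranyl acetate.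

Step 8
Reactants: 12 (2Z)-4-[(1R,3R)-1-(acetoxymethyl)-3-bromo-2,2-dimethyl-6-methylidenecyclohexyl]-2-methylbut-2-en-1-yl acetate
Product: 13 (2Z)-4-[(1R,3R)-3-bromo-1-(hydroxymethyl)-2,2-dimethyl-6-methylidenecyclohexyl]-2-methylbut-2-en-1-ol
Conditions: K2CO3 (cat.), MeOH, 0 °C to rt
Reagents that add atoms: none
Why: Base-catalysed transesterification should free both primary alcohols under conditions too mild to disturb the secondary neopentyl bromide.

Step 9
Reactants: 13 (2Z)-4-[(1R,3R)-3-bromo-1-(hydroxymethyl)-2,2-dimethyl-6-methylidenecyclohexyl]-2-methylbut-2-en-1-ol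
Product: 14 (2S,3S)-3-bromo-4-[(1R,3R)-3-bromo-1-(hydroxymethyl)-2,2-dimethyl-6-methylidenecyclohexyl]-2-chloro-2-methylbutan-1-ol
Conditions: NBS, ClTi(OiPr)3, chiral tridentate Schiff-base ligand (20 mol%), hexanes/CH2Cl2, −20 °C
Reagents that add atoms: N-bromosuccinimide, O=C1CCC(=O)N1Br; chlorotitanium triisopropoxide, CC(C)O[Ti](Cl)(OC(C)C)OC(C)C
Why: Titanium-mediated catalytic enantioselective bromochlorination of an allylic alcohol, in which the titanium-bound allylic alkoxide directs Br+ to the arm alkene and chloride is delivered anti to the tertiary carbon C9, so that the Z geometry fixes the relative and the ligand the absolute configuration of C9 and C10 independently of ring A.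

Step 10
Reactants: 14 (2S,3S)-3-bromo-4-[(1R,3R)-3-bromo-1-(hydroxymethyl)-2,2-dimethyl-6-methylidenecyclohexyl]-2-chloro-2-methylbutan-1-ol
Product: 15 (2S,3S)-3-bromo-4-[(1R,3R,6S)-3-bromo-1-(hydroxymethyl)-2,2,6-trimethylcyclohexyl]-2-chloro-2-methylbutan-1-ol
Conditions: [Ir(cod)(PCy3)(py)]PF6 (5 mol%), H2 (1 atm), CH2Cl2, 0 °C to rt
Reagents that add atoms: none
Why: Hydroxyl-directed homogeneous hydrogenation, in which the cationic iridium catalyst binds the homoallylic C7 hydroxymethyl group (on the face of ring A opposite to bromine and C11) and delivers H2 to C1 from that face, which should place the new methyl cis to C11 and to the C4 bromine.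

Step 11
Reactants: 15 (2S,3S)-3-bromo-4-[(1R,3R,6S)-3-bromo-1-(hydroxymethyl)-2,2,6-trimethylcyclohexyl]-2-chloro-2-methylbutan-1-ol
Product: 16 (1R,3R,6S)-3-bromo-1-[(2S,3S)-2-bromo-3-chloro-3-methyl-4-oxobutyl]-2,2,6-trimethylcyclohexane-1-carbaldehyde
Conditions: Dess–Martin periodinane, pyridine, CH2Cl2, 0 °C to rt
Reagents that add atoms: none
Why: Dess–Martin oxidation of both primary alcohols under buffered conditions; neither aldehyde has an α-hydrogen, so epimerisation and β-elimination of bromide are excluded.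

Step 12
Reactants: 16 (1R,3R,6S)-3-bromo-1-[(2S,3S)-2-bromo-3-chloro-3-methyl-4-oxobutyl]-2,2,6-trimethylcyclohexane-1-carbaldehyde
Product: 17 (1R,3R,6S)-3-bromo-1-[(2S,3S)-2-bromo-3-chloro-3-methylpent-4-en-1-yl]-1-ethenyl-2,2,6-trimethylcyclohexane
Conditions: Ph3PCH3Br, KN(SiMe3)2, THF, −78 to 0 °C
Reagents that add atoms: methyltriphenylphosphonium bromide, C[P+](c1ccccc1)(c1ccccc1)c1ccccc1.[Br-]
Why: Twofold Wittig methylenation of the two non-enolisable aldehydes with the smallest ylide at low temperature, where olefination should outrun base-induced elimination of the halides.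

Step 13
Reactants: 17 (1R,3R,6S)-3-bromo-1-[(2S,3S)-2-bromo-3-chloro-3-methylpent-4-en-1-yl]-1-ethenyl-2,2,6-trimethylcyclohexane
Product: 18 (1S,4R,6S,9S,10S)-4,10-dibromo-9-chloro-1,5,5,9-tetramethylspiro[5.5]undec-7-ene
Conditions: second-generation Grubbs catalyst RuCl2(=CHPh)(H2IMes)(PCy3) (10 mol%), toluene (2 mM), 60 °C
Reagents that add atoms: none
Why: Ring-closing metathesis: the ruthenium alkylidene loads on one vinyl group, adds to the other in a [2+2] cycloaddition to a ruthenacyclobutane and cycloreverts to the cyclohexene, with loss of ethylene as the driving force. The closest known reaction type is the ring-closing metathesis of 1,7-dienes whose two vinyl groups sit on fully substituted carbons, giving cyclohexenes. Ring B is closed as a six-membered ring by forming the C7=C8 bond, both alkene carbons endocyclic and the cis geometry enforced by the ring. No stereocentre is formed, and none of the five existing ones is epimerisable under these neutral conditions. The step needs cyclisation to win over oligomerisation and over ionisation of the tertiary allylic chloride: the quaternary carbons C6 and C9 hold the two vinyl groups together (gem-disubstituent effect), high dilution suppresses cross-metathesis, and the vicinal bromine at C10 together with the non-polar, Lewis-acid-free medium slows ionisation.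

Step 14
Reactants: 18 (1S,4R,6S,9S,10S)-4,10-dibromo-9-chloro-1,5,5,9-tetramethylspiro[5.5]undec-7-ene
Product: 19 (1S,4R,6S,9S,10S)-4,10-dibromo-9-chloro-1,5,5,9-tetramethylspiro[5.5]undecane
Conditions: 2-nitrobenzenesulfonylhydrazide, Et3N, CH2Cl2, rt
Reagents that add atoms: none
Why: Diimide reduction (concerted syn transfer of two hydrogens from HN=NH) should saturate the cis-disubstituted alkene without the hydrogenolysis of the allylic C–Cl or the C–Br bonds that a metal catalyst would risk.

**Compound list**

1 | 3-methylfuran-2(5H)-one | CC1=CCOC1=O | starting material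
2 | methyl (2Z)-4-bromo-2-methylbut-2-enoate | BrC/C=C(C)\C(=O)OC | intermediate
3 | methyl acetoacetate | CC(=O)CC(=O)OC | starting material
4 | dimethyl (2Z)-5-acetyl-2-methylhex-2-enedioate | COC(=O)/C(C)=C\CC(C(C)=O)C(=O)OC | intermediate
5 | sodium (2Z,5Z)-7-methoxy-3-(methoxycarbonyl)-6-methyl-7-oxohepta-2,5-dien-2-olate | COC(=O)/C(C)=C\C/C(C(=O)OC)=C(\C)[O-].[Na+] | intermediate
6 | dimethyl (2Z,5Z)-2-methyl-5-{1-[(trifluoromethanesulfonyl)oxy]ethylidene}hex-2-enedioate | COC(=O)/C(C)=C\C/C(C(=O)OC)=C(\C)OS(=O)(=O)C(F)(F)F | intermediate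
7 | 5-bromo-2-methylpent-2-ene | CC(C)=CCCBr | starting material
8 | (4-methylpent-3-en-1-yl)magnesium bromide | CC(C)=CCC[Mg]Br | intermediate
9 | methyl (2Z,5Z)-5-(methoxycarbonyl)-2,6,10-trimethylundeca-2,5,9-trienoate | COC(=O)/C(C)=C\C/C(C(=O)OC)=C(\C)CCC=C(C)C | intermediate
10 | (2Z,5Z)-5-(hydroxymethyl)-2,6,10-trimethylundeca-2,5,9-trien-1-ol | OC/C(C)=C\C/C(CO)=C(\C)CCC=C(C)C | intermediate
11 | (2Z,5Z)-5-(acetoxymethyl)-2,6,10-trimethylundeca-2,5,9-trien-1-yl acetate | CC(=O)OC/C(C)=C\C/C(COC(C)=O)=C(\C)CCC=C(C)C | intermediate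
12 | (2Z)-4-[(1R,3R)-1-(acetoxymethyl)-3-bromo-2,2-dimethyl-6-methylidenecyclohexyl]-2-methylbut-2-en-1-yl acetate | C=C1CC[C@@H](Br)C(C)(C)[C@]1(C/C=C(C)\COC(C)=O)COC(C)=O | intermediate
13 | (2Z)-4-[(1R,3R)-3-bromo-1-(hydroxymethyl)-2,2-dimethyl-6-methylidenecyclohexyl]-2-methylbut-2-en-1-ol | C=C1CC[C@@H](Br)C(C)(C)[C@]1(C/C=C(C)\CO)CO | intermediate
14 | (2S,3S)-3-bromo-4-[(1R,3R)-3-bromo-1-(hydroxymethyl)-2,2-dimethyl-6-methylidenecyclohexyl]-2-chloro-2-methylbutan-1-ol | C=C1CC[C@@H](Br)C(C)(C)[C@]1(C[C@H](Br)[C@@](C)(Cl)CO)CO | intermediate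
15 | (2S,3S)-3-bromo-4-[(1R,3R,6S)-3-bromo-1-(hydroxymethyl)-2,2,6-trimethylcyclohexyl]-2-chloro-2-methylbutan-1-ol | C[C@H]1CC[C@@H](Br)C(C)(C)[C@]1(C[C@H](Br)[C@@](C)(Cl)CO)CO | intermediate
16 | (1R,3R,6S)-3-bromo-1-[(2S,3S)-2-bromo-3-chloro-3-methyl-4-oxobutyl]-2,2,6-trimethylcyclohexane-1-carbaldehyde | C[C@H]1CC[C@@H](Br)C(C)(C)[C@]1(C[C@H](Br)[C@@](C)(Cl)C=O)C=O | intermediate
17 | (1R,3R,6S)-3-bromo-1-[(2S,3S)-2-bromo-3-chloro-3-methylpent-4-en-1-yl]-1-ethenyl-2,2,6-trimethylcyclohexane | C[C@H]1CC[C@@H](Br)C(C)(C)[C@]1(C[C@H](Br)[C@@](C)(Cl)C=C)C=C | intermediate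
18 | (1S,4R,6S,9S,10S)-4,10-dibromo-9-chloro-1,5,5,9-tetramethylspiro[5.5]undec-7-ene | C[C@H]1CC[C@@H](Br)C(C)(C)[C@]12C=C[C@](C)(Cl)[C@@H](Br)C2 | intermediate
19 | (1S,4R,6S,9S,10S)-4,10-dibromo-9-chloro-1,5,5,9-tetramethylspiro[5.5]undecane | C[C@H]1CC[C@@H](Br)C(C)(C)[C@]12CC[C@](C)(Cl)[C@@H](Br)C2 | target

**Totals and risks**

Total step count: 14. Longest linear sequence: 14 steps (1 to 19).

Steps most likely to fail:

Step 7 (low enantio-induction, transfer of the bromonium ion to the other alkenes, or interrupted cyclisation). Setting out from 11, cyclisation with the achiral bromonium source Et2SBr·SbCl5Br (MeNO2, −25 °C), a known reaction of geranyl-type acetates, should give 12 together with its enantiomer (2Z)-4-[(1S,3S)-1-(acetoxymethyl)-3-bromo-2,2-dimethyl-6-methylidenecyclohexyl]-2-methylbut-2-en-1-yl acetate F1. Methanolysis as in step 8 should give 13 and (2Z)-4-[(1S,3S)-3-bromo-1-(hydroxymethyl)-2,2-dimethyl-6-methylidenecyclohexyl]-2-methylbut-2-en-1-ol F2. The ligand-controlled bromochlorination of step 9 should then turn the pair into 14 and its diastereomer (2S,3S)-3-bromo-4-[(1S,3S)-3-bromo-1-(hydroxymethyl)-2,2-dimethyl-6-methylidenecyclohexyl]-2-chloro-2-methylbutan-1-ol F3, which is removed by chromatography; the route is rejoined at 14, at the cost of half the material.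

Step 13 (slow loading of the catalyst on either neopentyl vinyl group, leaving time for ionisation and allylic shift of the tertiary allylic chloride). Setting out from 16, Wittig olefination with the ylide from (hex-5-en-1-yl)triphenylphosphonium bromide and KN(SiMe3)2 should give the relay substrate (1S,3R,6S)-3-bromo-1-[(2S,3S,4Z)-2-bromo-3-chloro-3-methyldeca-4,9-dien-1-yl]-1-[(1Z)-hepta-1,6-dien-1-yl]-2,2,6-trimethylcyclohexane F4. In a relay ring-closing metathesis the catalyst loads on the unhindered terminal alkenes, expels cyclopentene and is delivered intramolecularly to C7 and C8 at lower temperature; this should give 18, where the route is rejoined.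

Step 9 (loss of regio- or enantiocontrol on the Z-trisubstituted allylic alcohol, or competing bromination of the C1 methylidene group). Setting out from 13, Sharpless asymmetric epoxidation (Ti(OiPr)4, diethyl tartrate, t-BuOOH) should give [(2S,3R)-3-{[(1R,3R)-3-bromo-1-(hydroxymethyl)-2,2-dimethyl-6-methylidenecyclohexyl]methyl}-2-methyloxiran-2-yl]methanol F5. Ti(OiPr)4-mediated opening with diethylammonium bromide at the secondary carbon C10 (inversion) should give (2S,3S)-3-bromo-4-[(1R,3R)-3-bromo-1-(hydroxymethyl)-2,2-dimethyl-6-methylidenecyclohexyl]-2-methylbutane-1,2-diol F6. Directed hydrogenation as in step 10 should give (2S,3S)-3-bromo-4-[(1R,3R,6S)-3-bromo-1-(hydroxymethyl)-2,2,6-trimethylcyclohexyl]-2-methylbutane-1,2-diol F7. Concentrated HCl at 0 °C should then replace only the tertiary hydroxyl by chloride, with retention through the bromine-bridged cation of the open chain, and the route is rejoined at 15.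

Further compounds
F1 | step 7 | (2Z)-4-[(1S,3S)-1-(acetoxymethyl)-3-bromo-2,2-dimethyl-6-methylidenecyclohexyl]-2-methylbut-2-en-1-yl acetate | C=C1CC[C@H](Br)C(C)(C)[C@@]1(C/C=C(C)\COC(C)=O)COC(C)=O
F2 | step 7 | (2Z)-4-[(1S,3S)-3-bromo-1-(hydroxymethyl)-2,2-dimethyl-6-methylidenecyclohexyl]-2-methylbut-2-en-1-ol | C=C1CC[C@H](Br)C(C)(C)[C@@]1(C/C=C(C)\CO)CO
F3 | step 7 | (2S,3S)-3-bromo-4-[(1S,3S)-3-bromo-1-(hydroxymethyl)-2,2-dimethyl-6-methylidenecyclohexyl]-2-chloro-2-methylbutan-1-ol | C=C1CC[C@H](Br)C(C)(C)[C@@]1(C[C@H](Br)[C@@](C)(Cl)CO)CO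
F4 | step 13 | (1S,3R,6S)-3-bromo-1-[(2S,3S,4Z)-2-bromo-3-chloro-3-methyldeca-4,9-dien-1-yl]-1-[(1Z)-hepta-1,6-dien-1-yl]-2,2,6-trimethylcyclohexane | C[C@H]1CC[C@@H](Br)C(C)(C)[C@]1(C[C@H](Br)[C@@](C)(Cl)/C=C\CCCC=C)/C=C\CCCC=C
F5 | step 9 | [(2S,3R)-3-{[(1R,3R)-3-bromo-1-(hydroxymethyl)-2,2-dimethyl-6-methylidenecyclohexyl]methyl}-2-methyloxiran-2-yl]methanol | C=C1CC[C@@H](Br)C(C)(C)[C@]1(C[C@@H]2[C@](C)(CO)O2)CO
F6 | step 9 | (2S,3S)-3-bromo-4-[(1R,3R)-3-bromo-1-(hydroxymethyl)-2,2-dimethyl-6-methylidenecyclohexyl]-2-methylbutane-1,2-diol | C=C1CC[C@@H](Br)C(C)(C)[C@]1(C[C@H](Br)[C@@](C)(O)CO)CO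
F7 | step 9 | (2S,3S)-3-bromo-4-[(1R,3R,6S)-3-bromo-1-(hydroxymethyl)-2,2,6-trimethylcyclohexyl]-2-methylbutane-1,2-diol | C[C@H]1CC[C@@H](Br)C(C)(C)[C@]1(C[C@H](Br)[C@@](C)(O)CO)CO
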